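Ring C is disconnected at O1–C8a, C4–C4a and O1–C2, giving a ring A aryne and a ring B 2-aryl-3-methoxyacrylic acid. The step exploits that O1–C8a and C4–C4a lie on adjacent ring A carbons and that the C5 oxygen next to C4a sends a carboxylate to C8a. In one operation the aryne inserts into the acid C–O bond and the phenoxide closes the pyranone by expelling methoxide. The aryne precursor is an ortho-silylaryl triflate bearing the C5, C6 and C7 oxygens and hydrogen at C8, which is hydroxylated last. Every hydroxyl to be freed travels as a methoxymethyl ether, so one acid treatment finishes the synthesis.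

Key step: step 10

Remark: compounds 1, 9 and 12 are taken as purchased; 13 is a racemic mixture of diastereomers whose stereocentres are destroyed in the same flask, so its configuration is left undefined.

Step 1
Reactants: 1 2-methoxybenzene-1,3-diol (2-methoxyresorcinol)
Product: 2 2-methoxy-1,3-bis(methoxymethoxy)benzene
Conditions: NaH, MOMCl, DMF, 0 °C → rt
Reagents that add atoms: chloromethyl methyl ether, COCCl
Why: Williamson-type O-alkylation of the two sodium phenoxides by the α-chloro ether (methoxymethyl ether formation) is fast at both equivalent hydroxyls and leaves the methyl ether alone.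

Step 2
Reactants: 2 2-methoxy-1,3-bis(methoxymethoxy)benzene
Product: 4 4-methoxy-3,5-bis(methoxymethoxy)phenol, via aryl boronate 3 (not isolated)
Conditions: [Ir(OMe)(cod)]2 (cat.), dtbpy (cat.), B2pin2, THF, 80 °C; then aq NaOH, H2O2, 0 °C
Reagents that add atoms: hydrogen peroxide, OO; bis(pinacolato)diboron, CC1(C)OB(OC1(C)C)B1OC(C)(C)C(C)(C)O1 (atoms kept only in 3)
Why: Iridium-catalysed aromatic C–H borylation (Hartwig–Miyaura borylation) is governed by sterics and should pick C5 of 2, the only C–H with no ortho substituent, and basic peroxide then converts the boronate into the phenol by boron-to-oxygen 1,2-aryl shift (boronate oxidation) under conditions that acetal ethers tolerate.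

Step 3
Reactants: 4 4-methoxy-3,5-bis(methoxymethoxy)phenol
Product: 5 2-bromo-4-methoxy-3,5-bis(methoxymethoxy)phenol
Conditions: NBS (1.0 equiv), CH2Cl2, −78 °C → 0 °C
Reagents that add atoms: N-bromosuccinimide, O=C1CCC(=O)N1Br
Why: Electrophilic aromatic bromination of the phenol can only occur at the two equivalent carbons ortho to the hydroxyl, the sole open ring positions, so one equivalent of NBS at low temperature should give a single monobromide.

Step 4
Reactants: 5 2-bromo-4-methoxy-3,5-bis(methoxymethoxy)phenol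
Product: 8 4-methoxy-3,5-bis(methoxymethoxy)-2-(trimethylsilyl)phenyl trifluoromethanesulfonate, via silyl ether 6 (not isolated), via lithium silylphenoxide 7 (not isolated)
Conditions: HMDS, THF, 65 °C, then evaporate; n-BuLi, THF, −78 °C; PhNTf2, −78 °C → rt
Reagents that add atoms: hexamethyldisilazane, C[Si](C)(C)N[Si](C)(C)C; N-phenylbis(trifluoromethanesulfonimide), O=S(=O)(N(c1ccccc1)S(=O)(=O)C(F)(F)F)C(F)(F)F
Why: O-Silylation, bromine–lithium exchange and 1,3 O→C silyl migration (retro-Brook rearrangement) move the trimethylsilyl group onto the carbon that carried bromine, between the phenoxide and the methoxymethoxy group, and triflation of the resulting lithium phenoxide with PhNTf2 completes the standard ortho-silylaryl triflate assembly without touching the acetals.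

Step 5
Reactants: 9 2,3-dimethoxyphenol
Product: 10 1,2-dimethoxy-3-(methoxymethoxy)benzene
Conditions: NaH, MOMCl, DMF, 0 °C → rt
Reagents that add atoms: chloromethyl methyl ether, COCCl
Why: Williamson-type O-alkylation of the sodium phenoxide by the α-chloro ether gives the methoxymethyl ether, a group that withstands every basic step up to the final acid treatment.

Step 6
Reactants: 10 1,2-dimethoxy-3-(methoxymethoxy)benzene
Product: 11 2-[3,4-dimethoxy-5-(methoxymethoxy)phenyl]-4,4,5,5-tetramethyl-1,3,2-dioxaborolane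
Conditions: [Ir(OMe)(cod)]2 (cat.), dtbpy (cat.), B2pin2, THF, 80 °C
Reagents that add atoms: bis(pinacolato)diboron, CC1(C)OB(OC1(C)C)B1OC(C)(C)C(C)(C)O1
Why: The same sterically controlled Hartwig–Miyaura C–H borylation should functionalise C5 of 10, the only ring C–H flanked by two hydrogens, giving the 3,4,5-trioxygenated aryl boronate directly.

Step 7
Reactants: 12 methyl (E)-3-methoxyprop-2-enoate
Product: 14 methyl (Z)-2-iodo-3-methoxyprop-2-enoate, via iodo acetate adduct 13 (not isolated)
Conditions: NIS, AcOH, CH2Cl2, rt; then Et3N, rt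
Reagents that add atoms: N-iodosuccinimide, O=C1CCC(=O)N1I; acetic acid, CC(=O)O (atoms kept only in 13)
Why: Electrophilic iodo-acetoxylation of the enol ether double bond followed by amine-induced elimination of acetic acid (addition–elimination α-halogenation of a β-alkoxyacrylate) should return the alkene with ester and methoxy still trans, which is the Z descriptor once iodine is on C2.

Step 8
Reactants: 11 2-[3,4-dimethoxy-5-(methoxymethoxy)phenyl]-4,4,5,5-tetramethyl-1,3,2-dioxaborolane; 14 methyl (Z)-2-iodo-3-methoxyprop-2-enoate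
Product: 15 methyl (E)-2-[3,4-dimethoxy-5-(methoxymethoxy)phenyl]-3-methoxyprop-2-enoate
Conditions: Pd(PPh3)4 (cat.), K3PO4, 1,4-dioxane/H2O, 85 °C
Reagents that add atoms: none
Why: Suzuki–Miyaura coupling of an alkenyl iodide with an aryl pinacol boronate under zerovalent palladium catalysis proceeds with retention of alkene geometry, so the aryl group replaces iodine and the (E)-β-methoxyacrylate results, the acetal being stable to the basic medium.

Step 9
Reactants: 15 methyl (E)-2-[3,4-dimethoxy-5-(methoxymethoxy)phenyl]-3-methoxyprop-2-enoate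
Product: 16 (E)-2-[3,4-dimethoxy-5-(methoxymethoxy)phenyl]-3-methoxyprop-2-enoic acid
Conditions: LiOH, THF/MeOH/H2O, rt; then 1 M HCl to pH 4, 0 °C
Reagents that add atoms: lithium hydroxide, [Li+].[OH-]
Why: Saponification (BAc2 ester hydrolysis) is selective because the β-methoxyacrylate, a vinylogous carbonate, resists conjugate attack by cold hydroxide, and acidification only to pH 4 at 0 °C spares the enol ether and the methoxymethyl ether.

Step 10
Reactants: 8 4-methoxy-3,5-bis(methoxymethoxy)-2-(trimethylsilyl)phenyl trifluoromethanesulfonate (1.5 equiv); 16 (E)-2-[3,4-dimethoxy-5-(methoxymethoxy)phenyl]-3-methoxyprop-2-enoic acid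
Product: 19 3-[3,4-dimethoxy-5-(methoxymethoxy)phenyl]-6-methoxy-5,7-bis(methoxymethoxy)-4H-chromen-4-one, via aryne 17 (not isolated), via cesium acylphenoxide 18 (not isolated)
Conditions: CsF (4 equiv), THF, 125 °C, sealed tube
Reagents that add atoms: none
Why: Fluoride removes the silyl group of 8 and triflate leaves, giving aryne 17; the cesium carboxylate of 16 adds through oxygen to the aryne carbon that becomes C8a, the one remote from the flanking methoxymethoxy group, and the aryl anion so formed at the future C4a attacks the neighbouring ester carbonyl through a four-membered alkoxide that opens to the ortho-acyl phenoxide 18. This is the fluoride-triggered insertion of an aryne into the C–O bond of a carboxylic acid (an anionic ortho-Fries type 1,3 O→C acyl shift), the closest known reaction type being that insertion with in situ oxa-Michael closure of unsaturated acids to chromanones and flavones. Ring C then closes by 6-endo-trig oxa-Michael addition of the phenoxide to the β-carbon of the β-methoxy enone followed by loss of methoxide (addition–elimination), which fixes the chromone C2=C3 bond. No stereocentre is formed, and the alkene geometry of 16 is lost without consequence. The step needs regioselective attack on an unsymmetrical aryne, which the inductive pull of the oxygen at the future C5 (a 3-alkoxyaryne with C8 left as C–H) should secure by polarising and distorting the triple bond toward attack at the distal carbon. It also needs oxygen rather than carbon nucleophilicity and acyl shift rather than protonation: 16 has no α-hydrogen, and the high temperature with excess CsF keeps free acid low.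

Step 11
Reactants: 19 3-[3,4-dimethoxy-5-(methoxymethoxy)phenyl]-6-methoxy-5,7-bis(methoxymethoxy)-4H-chromen-4-one
Product: 20 3-[3,4-dimethoxy-5-(methoxymethoxy)phenyl]-5-hydroxy-6-methoxy-7-(methoxymethoxy)-4H-chromen-4-one
Conditions: MgBr2·OEt2 (1.2 equiv), CH2Cl2/Et2O, 0 °C → rt; then aq NH4Cl
Reagents that add atoms: none
Why: Chelation-controlled Lewis-acid ether cleavage should be site-selective because magnesium is held in the six-membered pocket between the C4 carbonyl and the peri C5 oxygen, so bromide removes only that methoxymethyl group (the ortho-carbonyl selectivity MgBr2 also shows toward aryl benzyl ethers), while the C7 and C3' acetals have no carbonyl partner.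

Step 12
Reactants: 20 3-[3,4-dimethoxy-5-(methoxymethoxy)phenyl]-5-hydroxy-6-methoxy-7-(methoxymethoxy)-4H-chromen-4-one
Product: 22 5,7,8-trihydroxy-3-(3-hydroxy-4,5-dimethoxyphenyl)-6-methoxy-4H-chromen-4-one, via potassium aryl sulfate 21 (not isolated)
Conditions: K2S2O8, aq KOH, pyridine, 0 °C → rt, argon; then HCl, MeOH/H2O, Na2SO3, 60 °C
Reagents that add atoms: potassium peroxodisulfate, [K+].[K+].[O-]S(=O)(=O)OOS(=O)(=O)[O-]
Why: Elbs persulfate oxidation, established for 5-hydroxy-7-alkoxy flavones and isoflavones, should let the C5 phenoxide attack the peroxide oxygen through its para carbon C8, the only unsubstituted carbon of ring A, and hot methanolic HCl then hydrolyses the aryl sulfate 21 and both remaining methoxymethyl ethers in one operation while the product is kept acidic and reducing against autoxidation.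

Compound list
1 | 2-methoxybenzene-1,3-diol (2-methoxyresorcinol) | COc1c(O)cccc1O | starting material
2 | 2-methoxy-1,3-bis(methoxymethoxy)benzene | COCOc1cccc(OCOC)c1OC | intermediate
3 | 2-[4-methoxy-3,5-bis(methoxymethoxy)phenyl]-4,4,5,5-tetramethyl-1,3,2-dioxaborolane (not isolated) | COCOc1cc(B2OC(C)(C)C(C)(C)O2)cc(OCOC)c1OC | intermediate
4 | 4-methoxy-3,5-bis(methoxymethoxy)phenol | COCOc1cc(O)cc(OCOC)c1OC | intermediate
5 | 2-bromo-4-methoxy-3,5-bis(methoxymethoxy)phenol | COCOc1cc(O)c(Br)c(OCOC)c1OC | intermediate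
6 | [2-bromo-4-methoxy-3,5-bis(methoxymethoxy)phenoxy]trimethylsilane (not isolated) | COCOc1cc(O[Si](C)(C)C)c(Br)c(OCOC)c1OC | intermediate
7 | lithium 4-methoxy-3,5-bis(methoxymethoxy)-2-(trimethylsilyl)phenolate (not isolated) | COCOc1cc([O-])c([Si](C)(C)C)c(OCOC)c1OC.[Li+] | intermediate
8 | 4-methoxy-3,5-bis(methoxymethoxy)-2-(trimethylsilyl)phenyl trifluoromethanesulfonate | COCOc1cc(OS(=O)(=O)C(F)(F)F)c([Si](C)(C)C)c(OCOC)c1OC | intermediate
9 | 2,3-dimethoxyphenol | COc1cccc(O)c1OC | starting material
10 | 1,2-dimethoxy-3-(methoxymethoxy)benzene | COCOc1cccc(OC)c1OC | intermediate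
11 | 2-[3,4-dimethoxy-5-(methoxymethoxy)phenyl]-4,4,5,5-tetramethyl-1,3,2-dioxaborolane | COCOc1cc(B2OC(C)(C)C(C)(C)O2)cc(OC)c1OC | intermediate
12 | methyl (E)-3-methoxyprop-2-enoate | CO/C=C/C(=O)OC | starting material
13 | methyl 3-acetoxy-2-iodo-3-methoxypropanoate (racemic diastereomer mixture, not isolated) | COC(=O)C(I)C(OC)OC(C)=O | intermediate
14 | methyl (Z)-2-iodo-3-methoxyprop-2-enoate | COC(=O)/C(I)=C/OC | intermediate
15 | methyl (E)-2-[3,4-dimethoxy-5-(methoxymethoxy)phenyl]-3-methoxyprop-2-enoate | COC(=O)/C(=C/OC)c1cc(OC)c(OC)c(OCOC)c1 | intermediate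
16 | (E)-2-[3,4-dimethoxy-5-(methoxymethoxy)phenyl]-3-methoxyprop-2-enoic acid | OC(=O)/C(=C/OC)c1cc(OC)c(OC)c(OCOC)c1 | intermediate
17 | 4-methoxy-3,5-bis(methoxymethoxy)benzyne (1,2-didehydrobenzene, not isolated) | COCOC1=CC#CC(OCOC)=C1OC | intermediate
18 | cesium 2-{(E)-2-[3,4-dimethoxy-5-(methoxymethoxy)phenyl]-3-methoxyprop-2-enoyl}-4-methoxy-3,5-bis(methoxymethoxy)phenolate (not isolated) | COCOc1cc([O-])c(C(=O)/C(=C/OC)c2cc(OC)c(OC)c(OCOC)c2)c(OCOC)c1OC.[Cs+] | intermediate
19 | 3-[3,4-dimethoxy-5-(methoxymethoxy)phenyl]-6-methoxy-5,7-bis(methoxymethoxy)-4H-chromen-4-one | COCOc1cc2occ(-c3cc(OC)c(OC)c(OCOC)c3)c(=O)c2c(OCOC)c1OC | intermediate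
20 | 3-[3,4-dimethoxy-5-(methoxymethoxy)phenyl]-5-hydroxy-6-methoxy-7-(methoxymethoxy)-4H-chromen-4-one | COCOc1cc2occ(-c3cc(OC)c(OC)c(OCOC)c3)c(=O)c2c(O)c1OC | intermediate
21 | potassium 3-[3,4-dimethoxy-5-(methoxymethoxy)phenyl]-5-hydroxy-6-methoxy-7-(methoxymethoxy)-4-oxo-4H-chromen-8-yl sulfate (not isolated) | COCOc1c(OS(=O)(=O)[O-])c2occ(-c3cc(OC)c(OC)c(OCOC)c3)c(=O)c2c(O)c1OC.[K+] | intermediate
22 | 5,7,8-trihydroxy-3-(3-hydroxy-4,5-dimethoxyphenyl)-6-methoxy-4H-chromen-4-one (5,7,8,3'-tetrahydroxy-6,4',5'-trimethoxyisoflavone) | COc1cc(-c2coc3c(O)c(O)c(OC)c(O)c3c2=O)cc(O)c1OC | target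

Total step count: 12.
Longest linear sequence: 7 steps (steps 1–4 then 10–12; the ring B branch, steps 5, 6, 8, 9 then 10–12, is equally long).

Steps most likely to fail

Step 10. The aryl anion may be protonated before the acyl shift, which would stop at an aryl ester that cannot close ring C, or the carboxylate may attack the wrong aryne carbon. The fallback uses no aryne and fixes the regiochemistry by the position of a halogen. It sets out from bromophenol 5 and acid 16. Carbodiimide esterification (EDC·HCl, DMAP, CH2Cl2) should give 2-bromo-4-methoxy-3,5-bis(methoxymethoxy)phenyl (E)-2-[3,4-dimethoxy-5-(methoxymethoxy)phenyl]-3-methoxyprop-2-enoate F1. Bromine–lithium exchange (t-BuLi, THF, −95 °C) then triggers the known anionic ortho-Fries shift of the acyl group to the carbon that carried bromine, giving lithium 2-{(E)-2-[3,4-dimethoxy-5-(methoxymethoxy)phenyl]-3-methoxyprop-2-enoyl}-4-methoxy-3,5-bis(methoxymethoxy)phenolate F2. On warming, F2 should close ring C by oxa-Michael addition and loss of methoxide, and the route is rejoined at 19.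

Step 12. Over-oxidation of the electron-rich ring and hydroxide-induced opening of the pyranone compete with para attack on peroxodisulfate, so conversion may stall or material may be lost. The fallback replaces the alkaline persulfate by a neutral quinone route and sets out from 20. Teuber oxidation with Fremy's salt ((KSO3)2NO, KH2PO4 buffer, acetone/H2O) should take the phenol, whose para position is free, to 3-[3,4-dimethoxy-5-(methoxymethoxy)phenyl]-6-methoxy-7-(methoxymethoxy)-4H-chromene-4,5,8-trione F3. Reduction with Na2S2O4 (EtOAc/H2O) should give 3-[3,4-dimethoxy-5-(methoxymethoxy)phenyl]-5,8-dihydroxy-6-methoxy-7-(methoxymethoxy)-4H-chromen-4-one F4. HCl in MeOH then removes both acetals, and the route is rejoined at 22.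

Step 11. Site-selectivity may be lost if a second acetal (at C7 or C3') is cleaved before the peri one is fully gone. The fallback gives up selective deprotection in favour of selective reprotection and sets out from 19. HCl in MeOH at 50 °C removes all three acetals to give 5,7-dihydroxy-3-(3-hydroxy-4,5-dimethoxyphenyl)-6-methoxy-4H-chromen-4-one F5. Benzylation (BnBr, 2.2 equiv, K2CO3, acetone, reflux) leaves the hydrogen-bonded C5 hydroxyl untouched and should give 7-(benzyloxy)-3-[3-(benzyloxy)-4,5-dimethoxyphenyl]-5-hydroxy-6-methoxy-4H-chromen-4-one F6. Elbs oxidation (K2S2O8, aq KOH, pyridine) leads through potassium 7-(benzyloxy)-3-[3-(benzyloxy)-4,5-dimethoxyphenyl]-5-hydroxy-6-methoxy-4-oxo-4H-chromen-8-yl sulfate F7, and acid hydrolysis gives 7-(benzyloxy)-3-[3-(benzyloxy)-4,5-dimethoxyphenyl]-5,8-dihydroxy-6-methoxy-4H-chromen-4-one F8. Hydrogenolysis (H2, Pd/C, EtOAc/MeOH, rt) removes both benzyl groups, and the route is rejoined at 22.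

Further compounds
F1 | step 10 | 2-bromo-4-methoxy-3,5-bis(methoxymethoxy)phenyl (E)-2-[3,4-dimethoxy-5-(methoxymethoxy)phenyl]-3-methoxyprop-2-enoate | O=C(Oc1cc(OCOC)c(OC)c(OCOC)c1Br)/C(=C/OC)c1cc(OC)c(OC)c(OCOC)c1
F2 | step 10 | lithium 2-{(E)-2-[3,4-dimethoxy-5-(methoxymethoxy)phenyl]-3-methoxyprop-2-enoyl}-4-methoxy-3,5-bis(methoxymethoxy)phenolate | COCOc1cc([O-])c(C(=O)/C(=C/OC)c2cc(OC)c(OC)c(OCOC)c2)c(OCOC)c1OC.[Li+]
F3 | step 12 | 3-[3,4-dimethoxy-5-(methoxymethoxy)phenyl]-6-methoxy-7-(methoxymethoxy)-4H-chromene-4,5,8-trione | COCOC1=C(OC)C(=O)C2=C(OC=C(c3cc(OC)c(OC)c(OCOC)c3)C2=O)C1=O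
F4 | step 12 | 3-[3,4-dimethoxy-5-(methoxymethoxy)phenyl]-5,8-dihydroxy-6-methoxy-7-(methoxymethoxy)-4H-chromen-4-one | COCOc1c(O)c2occ(-c3cc(OC)c(OC)c(OCOC)c3)c(=O)c2c(O)c1OC
F5 | step 11 | 5,7-dihydroxy-3-(3-hydroxy-4,5-dimethoxyphenyl)-6-methoxy-4H-chromen-4-one | COc1cc(-c2coc3cc(O)c(OC)c(O)c3c2=O)cc(O)c1OC
F6 | step 11 | 7-(benzyloxy)-3-[3-(benzyloxy)-4,5-dimethoxyphenyl]-5-hydroxy-6-methoxy-4H-chromen-4-one | COc1cc(-c2coc3cc(OCc4ccccc4)c(OC)c(O)c3c2=O)cc(OCc5ccccc5)c1OC
F7 | step 11 | potassium 7-(benzyloxy)-3-[3-(benzyloxy)-4,5-dimethoxyphenyl]-5-hydroxy-6-methoxy-4-oxo-4H-chromen-8-yl sulfate | COc1cc(-c2coc3c(OS(=O)(=O)[O-])c(OCc4ccccc4)c(OC)c(O)c3c2=O)cc(OCc5ccccc5)c1OC.[K+]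
F8 | step 11 | 7-(benzyloxy)-3-[3-(benzyloxy)-4,5-dimethoxyphenyl]-5,8-dihydroxy-6-methoxy-4H-chromen-4-one | COc1cc(-c2coc3c(O)c(OCc4ccccc4)c(OC)c(O)c3c2=O)cc(OCc5ccccc5)c1OC
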